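**Retrosynthetic overview**

1. The last bond made is the C–C single bond of the (E,E)-diene, by Suzuki–Miyaura coupling of an alkenyl boronate (lactam half) with an (E)-alkenyl iodide (tetronic acid half).
2. Ring A (the 1,5-dihydropyrrol-2-one) is formed first, in one operation from four components: a terminal alkyne, CO, formaldehyde and (2S)-2-methylbutan-1-amine (nickel-catalysed [2+2+1] through the N-methylene imine made in the flask). This is possible because ring A (N1–C2(=O)–C3=C4–C5) carries only hydrogen at C4 and C5 and its single carbon substituent at C3, next to the carbonyl: C3/C4 are a terminal alkyne, C2 is CO, and C5–N1 is the formaldehyde imine of the side-chain amine.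
3. The alkyne comes from hepta-1,6-diyne by copper-catalysed syn-methylboration, which sets the (E)-trisubstituted alkene.
4. The east half starts from (S)-citronellal (C-methyl stereocentre; aldehyde → alkyne → (E)-alkenyl iodide); Still–Gennari olefination gives the (Z)-trisubstituted alkene and an auxiliary-controlled glycolate alkylation sets the oxygen-bearing stereocentre.
5. Ring B (tetronic acid) is closed last within the east half by Dieckmann cyclization, before the two halves are joined.

Key step: step 2

Remark: (S)-citronellal 6, (2S)-2-methylbutan-1-amine 3 and the butane-2,3-diacetal-protected glycolate 16 are taken as catalogue reagents of high enantiomeric purity.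

**Route**

Step 1
Reactants: 1 hepta-1,6-diyne (3 equiv)
Product: 2 4,4,5,5-tetramethyl-2-[(1E)-2-methylhept-1-en-6-yn-1-yl]-1,3,2-dioxaborolane
Conditions: B2pin2 (1.0 equiv), MeI (3 equiv), CuCl (5 mol%), Xantphos (5 mol%), NaOtBu (1.2 equiv), THF, rt; excess 1 recovered by distillation
Reagents that add atoms: bis(pinacolato)diboron, CC1(C)OB(OC1(C)C)B1OC(C)(C)C(C)(C)O1; iodomethane, CI
Why: Copper-catalysed methylboration (carboboration) of a terminal alkyne, in which syn-borylcupration places boron on the terminal carbon and the alkenylcopper is methylated with retention, fixes the (E) geometry of the trisubstituted alkene, and the excess of the cheap diyne should hold the reaction at one alkyne.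

Step 2
Reactants: 2 4,4,5,5-tetramethyl-2-[(1E)-2-methylhept-1-en-6-yn-1-yl]-1,3,2-dioxaborolane; 3 (2S)-2-methylbutan-1-amine (1.5 equiv)
Product: 5 1-[(2S)-2-methylbutyl]-3-[(4E)-4-methyl-5-(4,4,5,5-tetramethyl-1,3,2-dioxaborolan-2-yl)pent-4-en-1-yl]-1,5-dihydro-2H-pyrrol-2-one, via (2S)-2-methyl-N-methylidenebutan-1-amine 4 (not isolated)
Conditions: 3, paraformaldehyde (1.4 equiv of CH2O), 4 Å molecular sieves, toluene, 60 °C, 2 h; then Ni(cod)2 (10 mol%), P(c-C5H9)3 (20 mol%), CO (about 1.5 equiv, fed slowly from a gas syringe under N2), 80 °C, 2 added over 6 h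
Reagents that add atoms: paraformaldehyde (as formaldehyde), C=O; carbon monoxide, [C-]#[O+]
Why: Proposed new method: amine 3 and formaldehyde first condense over the sieves to the N-methylene imine 4, which binds side-on to zerovalent nickel together with the terminal alkyne of 2; oxidative cyclization joins the imine CH2 carbon to the alkyne CH terminus and gives a five-membered azanickelacycle (Ni–N and Ni–C(chain)=CH), CO inserts into this metallacycle, and reductive elimination releases the lactam and returns zerovalent nickel. The closest known reaction type is the nickel-catalysed [2+2+1] carbonylative cycloaddition of N-sulfonyl aldimines, internal alkynes and CO (an aza-Pauson–Khand reaction), supported by nickel-catalysed C–C coupling of N-alkyl aldimines with alkynes; not yet shown are an N-alkyl formaldimine made in the flask and a terminal alkyne as partners. Ring A is the only ring closed, in a formal [2+2+1] mode: C4–C5 by oxidative cyclization, C2–C3 and N1–C2 by CO insertion and reductive elimination. No stereocentre is created, and the (S) centre of the N-substituent lies two bonds from the nearest reacting atom and has no pathway for epimerization. The step needs regioselectivity (chain at C3, next to the carbonyl) and chemoselectivity over alkyne cyclotrimerization, 2:1 alkyne–imine adducts and an oxygen analogue from free formaldehyde: the first is secured by the terminal alkyne itself, whose CH end is the less hindered carbon and so takes the unsubstituted imine carbon while the chain-bearing carbon stays on nickel and later takes CO (a small trialkylphosphine keeps this bias), the others by slow addition of 2 to excess imine under a low standing concentration of CO and by consuming the formaldehyde with a slight excess of 3 before nickel is added. The alkenyl boronate of 2 is trisubstituted, a poor ligand for zerovalent nickel and unable to transmetalate without base, so it should be carried through unchanged.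

Step 3
Reactants: 6 (3S)-3,7-dimethyloct-6-enal ((S)-citronellal)
Product: 8 (3S)-3,7-dimethyloct-6-en-1-yne, via alkenyl nonaflate 7 (not isolated)
Conditions: n-C4F9SO2F (1.3 equiv), phosphazene base P2-Et (2.5 equiv), DMF, −20 °C → rt
Reagents that add atoms: none
Why: One-pot conversion of an enolizable aldehyde into a terminal alkyne, by O-sulfonylation of the enolate to the alkenyl nonaflate and base-induced elimination of nonaflate, keeps the C3 stereocentre because it is β to the carbonyl and not acidic.

Step 4
Reactants: 8 (3S)-3,7-dimethyloct-6-en-1-yne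
Product: 10 (1E,3S)-1-iodo-3,7-dimethylocta-1,6-diene, via alkenylzirconocene chloride 9 (not isolated)
Conditions: Cp2Zr(H)Cl (1.2 equiv), THF, rt, dark; then I2 (1.2 equiv), 0 °C
Reagents that add atoms: iodine, II
Why: Hydrozirconation adds Zr–H syn with zirconium at the terminal alkyne carbon much faster than at the trisubstituted alkene, and iodinolysis of the C–Zr bond with retention gives the (E)-alkenyl iodide.

Step 5
Reactants: 10 (1E,3S)-1-iodo-3,7-dimethylocta-1,6-diene
Product: 12 (4S,5E)-6-iodo-4-methylhex-5-enal, via epoxide 11 (not isolated)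
Conditions: mCPBA (1.05 equiv), CH2Cl2, 0 °C; then H5IO6 (1.2 equiv), THF/H2O, 0 °C → rt
Reagents that add atoms: 3-chloroperbenzoic acid, OOC(=O)c1cccc(Cl)c1
Why: Prilezhaev epoxidation is selective for the electron-rich trisubstituted alkene over the iodoalkene, and periodic acid opens the epoxide and cleaves the resulting glycol (oxidative glycol cleavage) to the aldehyde and acetone without touching the stereocentre.

Step 6
Reactants: 12 (4S,5E)-6-iodo-4-methylhex-5-enal
Product: 13 methyl (2Z,6S,7E)-8-iodo-2,6-dimethylocta-2,7-dienoate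
Conditions: methyl 2-[bis(2,2,2-trifluoroethoxy)phosphoryl]propanoate (1.2 equiv), KN(SiMe3)2 (1.15 equiv), 18-crown-6, THF, −78 °C
Reagents that add atoms: methyl 2-[bis(2,2,2-trifluoroethoxy)phosphoryl]propanoate, COC(=O)C(C)P(=O)(OCC(F)(F)F)OCC(F)(F)F
Why: Still–Gennari olefination, in which the trifluoroethyl phosphonate and a dissociated potassium counter-ion make elimination from the kinetic adduct fast, should give the (Z)-trisubstituted enoate with the ester cis to the chain.

Step 7
Reactants: 13 methyl (2Z,6S,7E)-8-iodo-2,6-dimethylocta-2,7-dienoate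
Product: 14 (2Z,6S,7E)-8-iodo-2,6-dimethylocta-2,7-dien-1-ol
Conditions: i-Bu2AlH (2.3 equiv), CH2Cl2, −78 °C; aq. potassium sodium tartrate work-up
Reagents that add atoms: none
Why: 1,2-Reduction of the conjugated ester by the aluminium hydride gives the allylic alcohol without change of alkene geometry and leaves the alkenyl iodide intact.

Step 8
Reactants: 14 (2Z,6S,7E)-8-iodo-2,6-dimethylocta-2,7-dien-1-ol
Product: 15 (1E,3S,6Z)-8-bromo-1-iodo-3,7-dimethylocta-1,6-diene
Conditions: PBr3 (0.4 equiv), Et2O, −10 °C; used crude at once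
Reagents that add atoms: phosphorus tribromide, BrP(Br)Br
Why: Bromination of a primary allylic alcohol through its phosphite ester proceeds by SN2 displacement at low temperature and should keep the (Z) geometry.

Step 9
Reactants: 16 (5R,6R)-5,6-dimethoxy-5,6-dimethyl-1,4-dioxan-2-one (1.2 equiv); 15 (1E,3S,6Z)-8-bromo-1-iodo-3,7-dimethylocta-1,6-diene
Product: 18 (3S,5R,6R)-3-[(2Z,6S,7E)-8-iodo-2,6-dimethylocta-2,7-dien-1-yl]-5,6-dimethoxy-5,6-dimethyl-1,4-dioxan-2-one, via lithium enolate 17 (not isolated)
Conditions: LiN(SiMe3)2 (1.2 equiv), THF, −78 °C; then 15, −78 → −40 °C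
Reagents that add atoms: none
Why: Diastereoselective enolate alkylation of the diacetal-protected glycolate, in which the bromide enters anti to the axial methoxy group at C5 (1,3 to the enolate carbon) so that the new substituent is equatorial, sets C3 as (S) (the future C5 of ring B), and SN2 attack at the primary allylic carbon keeps the (Z)-alkene.

Step 10
Reactants: 18 (3S,5R,6R)-3-[(2Z,6S,7E)-8-iodo-2,6-dimethylocta-2,7-dien-1-yl]-5,6-dimethoxy-5,6-dimethyl-1,4-dioxan-2-one
Product: 19 methyl (2S,4Z,8S,9E)-2-hydroxy-10-iodo-4,8-dimethyldeca-4,9-dienoate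
Conditions: anhydrous HCl (0.5 M in MeOH), rt
Reagents that add atoms: methanol, CO
Why: Acid-catalysed transacetalization and transesterification in methanol remove the diacetal and open the lactone to the α-hydroxy methyl ester without touching the α-stereocentre.

Step 11
Reactants: 19 methyl (2S,4Z,8S,9E)-2-hydroxy-10-iodo-4,8-dimethyldeca-4,9-dienoate
Product: 20 methyl (2S,4Z,8S,9E)-10-iodo-4,8-dimethyl-2-(propanoyloxy)deca-4,9-dienoate
Conditions: (EtCO)2O (1.5 equiv), Et3N, DMAP (cat.), CH2Cl2, 0 °C → rt
Reagents that add atoms: propanoic anhydride, CCC(=O)OC(=O)CC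
Why: DMAP-catalysed O-acylation of the secondary alcohol installs the propanoate that supplies C2, C3 and the C3 methyl group of ring B.

Step 12
Reactants: 20 methyl (2S,4Z,8S,9E)-10-iodo-4,8-dimethyl-2-(propanoyloxy)deca-4,9-dienoate
Product: 21 (5S)-4-hydroxy-5-[(2Z,6S,7E)-8-iodo-2,6-dimethylocta-2,7-dien-1-yl]-3-methylfuran-2(5H)-one
Conditions: LiN(SiMe3)2 (2.5 equiv), THF, −78 → 0 °C; 1 M HCl work-up
Reagents that add atoms: none
Why: Dieckmann cyclization (5-exo-trig attack of the propanoate enolate on the methyl ester) closes ring B and is driven by formation of the stabilized tetronate anion, and low temperature should keep the configuration at C5.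

Step 13
Reactants: 5 1-[(2S)-2-methylbutyl]-3-[(4E)-4-methyl-5-(4,4,5,5-tetramethyl-1,3,2-dioxaborolan-2-yl)pent-4-en-1-yl]-1,5-dihydro-2H-pyrrol-2-one; 21 (5S)-4-hydroxy-5-[(2Z,6S,7E)-8-iodo-2,6-dimethylocta-2,7-dien-1-yl]-3-methylfuran-2(5H)-one
Product: 22 (5S)-4-hydroxy-3-methyl-5-[(2Z,6S,7E,9E)-2,6,10-trimethyl-13-{1-[(2S)-2-methylbutyl]-2-oxo-2,5-dihydro-1H-pyrrol-3-yl}trideca-2,7,9-trien-1-yl]furan-2(5H)-one (CNP0256696.3)
Conditions: Pd(dppf)Cl2 (5 mol%), K3PO4 (4 equiv, aq.), THF, 45 °C, degassed; then 1 M HCl to pH 2–3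
Reagents that add atoms: none
Why: Suzuki–Miyaura coupling of an (E)-alkenyl iodide with a trisubstituted alkenyl pinacol boronate proceeds with retention at both partners and gives the (E,E)-diene, while the tetronic acid is carried as its inert potassium salt and the lactam is stable to aqueous phosphate.

**Compound list**

1 | hepta-1,6-diyne | C#CCCCC#C | starting material
2 | 4,4,5,5-tetramethyl-2-[(1E)-2-methylhept-1-en-6-yn-1-yl]-1,3,2-dioxaborolane | C#CCCC/C(C)=C/B1OC(C)(C)C(C)(C)O1 | intermediate
3 | (2S)-2-methylbutan-1-amine | CC[C@H](C)CN | starting material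
4 | (2S)-2-methyl-N-methylidenebutan-1-amine | CC[C@H](C)CN=C | intermediate
5 | 1-[(2S)-2-methylbutyl]-3-[(4E)-4-methyl-5-(4,4,5,5-tetramethyl-1,3,2-dioxaborolan-2-yl)pent-4-en-1-yl]-1,5-dihydro-2H-pyrrol-2-one | CC[C@H](C)CN1CC=C(CCC/C(C)=C/B2OC(C)(C)C(C)(C)O2)C1=O | intermediate
6 | (3S)-3,7-dimethyloct-6-enal ((S)-citronellal) | O=CC[C@@H](C)CCC=C(C)C | starting material
7 | (3S)-3,7-dimethylocta-1,6-dien-1-yl nonafluorobutane-1-sulfonate (E/Z mixture) | FC(F)(F)C(F)(F)C(F)(F)C(F)(F)S(=O)(=O)OC=C[C@@H](C)CCC=C(C)C | intermediate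
8 | (3S)-3,7-dimethyloct-6-en-1-yne | C#C[C@@H](C)CCC=C(C)C | intermediate
9 | chloridobis(cyclopentadienyl)[(1E,3S)-3,7-dimethylocta-1,6-dien-1-yl]zirconium | Cl[Zr](C1C=CC=C1)(C1C=CC=C1)/C=C/[C@@H](C)CCC=C(C)C | intermediate
10 | (1E,3S)-1-iodo-3,7-dimethylocta-1,6-diene | I/C=C/[C@@H](C)CCC=C(C)C | intermediate
11 | 3-[(3S,4E)-5-iodo-3-methylpent-4-en-1-yl]-2,2-dimethyloxirane (both epimers at the oxirane carbon) | I/C=C/[C@@H](C)CCC1OC1(C)C | intermediate
12 | (4S,5E)-6-iodo-4-methylhex-5-enal | I/C=C/[C@@H](C)CCC=O | intermediate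
13 | methyl (2Z,6S,7E)-8-iodo-2,6-dimethylocta-2,7-dienoate | I/C=C/[C@@H](C)CC/C=C(/C)C(=O)OC | intermediate
14 | (2Z,6S,7E)-8-iodo-2,6-dimethylocta-2,7-dien-1-ol | I/C=C/[C@@H](C)CC/C=C(/C)CO | intermediate
15 | (1E,3S,6Z)-8-bromo-1-iodo-3,7-dimethylocta-1,6-diene | I/C=C/[C@@H](C)CC/C=C(/C)CBr | intermediate
16 | (5R,6R)-5,6-dimethoxy-5,6-dimethyl-1,4-dioxan-2-one | O=C1CO[C@@](C)(OC)[C@](C)(OC)O1 | starting material
17 | lithium enolate of 16, lithium (5R,6R)-5,6-dimethoxy-5,6-dimethyl-5,6-dihydro-1,4-dioxin-2-olate | [Li]OC1=CO[C@@](C)(OC)[C@](C)(OC)O1 | intermediate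
18 | (3S,5R,6R)-3-[(2Z,6S,7E)-8-iodo-2,6-dimethylocta-2,7-dien-1-yl]-5,6-dimethoxy-5,6-dimethyl-1,4-dioxan-2-one | I/C=C/[C@@H](C)CC/C=C(/C)C[C@@H]1O[C@@](C)(OC)[C@](C)(OC)OC1=O | intermediate
19 | methyl (2S,4Z,8S,9E)-2-hydroxy-10-iodo-4,8-dimethyldeca-4,9-dienoate | I/C=C/[C@@H](C)CC/C=C(/C)C[C@@H](C(=O)OC)O | intermediate
20 | methyl (2S,4Z,8S,9E)-10-iodo-4,8-dimethyl-2-(propanoyloxy)deca-4,9-dienoate | I/C=C/[C@@H](C)CC/C=C(/C)C[C@@H](C(=O)OC)OC(=O)CC | intermediate
21 | (5S)-4-hydroxy-5-[(2Z,6S,7E)-8-iodo-2,6-dimethylocta-2,7-dien-1-yl]-3-methylfuran-2(5H)-one | I/C=C/[C@@H](C)CC/C=C(/C)C[C@@H]1OC(=O)C(C)=C1O | intermediate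
22 | (5S)-4-hydroxy-3-methyl-5-[(2Z,6S,7E,9E)-2,6,10-trimethyl-13-{1-[(2S)-2-methylbutyl]-2-oxo-2,5-dihydro-1H-pyrrol-3-yl}trideca-2,7,9-trien-1-yl]furan-2(5H)-one | CC[C@H](C)CN1CC=C(CCC/C(C)=C/C=C/[C@@H](C)CC/C=C(/C)C[C@@H]2OC(=O)C(C)=C2O)C1=O | target

**Step count and risks**

Total step count: 13. Longest linear sequence: 11 steps (steps 3 to 13, from (S)-citronellal 6).

The three steps most likely to fail:

Step 2 (key step, proposed new method). What may go wrong: loss of regiocontrol in the oxidative cyclization (chain placed at C4 instead of C3), alkyne cyclotrimerization outrunning the four-component union, self-association of the N-methylene imine that leaves too little monomer for nickel, or arrest of the catalyst as nickel carbonyls. The fallback sets out from 2 (together with amine 3) and comes back to the route at 5, using known chemistry only. Amine 3 (in excess) is mono-allylated with allyl bromide (K2CO3, MeCN) to N-[(2S)-2-methylbutyl]prop-2-en-1-amine F1. Palladium-catalysed branched-selective hydroaminocarbonylation of the terminal alkyne of 2 with F1 and CO (Pd(OAc)2, 2-pyridyldiphenylphosphine, MsOH, CO 1 atm) gives the 2-substituted acrylamide (6E)-6-methyl-2-methylidene-N-[(2S)-2-methylbutyl]-N-(prop-2-en-1-yl)-7-(4,4,5,5-tetramethyl-1,3,2-dioxaborolan-2-yl)hept-6-enamide F2. Ring-closing metathesis with the second-generation Grubbs catalyst (CH2Cl2, 40 °C) then closes ring A between the acrylamide methylidene and the N-allyl group with loss of ethene, giving 5.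

Step 1. What may go wrong: reaction at both alkynes, cyclization of the alkenylcopper onto the second alkyne, or methylation of a copper acetylide. The fallback sets out from 1 and comes back at 2. Diyne 1 is mono-silylated (n-BuLi 1 equiv, THF, −78 °C; Me3SiCl) to trimethyl(hepta-1,6-diyn-1-yl)silane F3, which is separated by distillation. The same copper-catalysed methylboration then finds only one terminal alkyne and gives trimethyl[(6E)-6-methyl-7-(4,4,5,5-tetramethyl-1,3,2-dioxaborolan-2-yl)hept-6-en-1-yn-1-yl]silane F4. K2CO3 in MeOH at rt removes the silyl group to give 2.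

Step 12. What may go wrong: deprotonation at the oxygen-bearing stereocentre competing with enolization of the propanoate, which erodes the configuration at C5 of ring B, or retro-Claisen cleavage of the ester. The fallback sets out from 19 and comes back at 21. Alcohol 19 is acylated with 2-bromopropanoyl bromide (pyridine, CH2Cl2, −20 °C) to methyl (2S,4Z,8S,9E)-2-[(2-bromopropanoyl)oxy]-10-iodo-4,8-dimethyldeca-4,9-dienoate F5 (both epimers at the bromine-bearing carbon). SmI2 (2.2 equiv, THF, −78 °C) reduces the C–Br bond to the samarium enolate, which closes ring B by intramolecular Reformatsky-type acylation of the methyl ester under non-basic conditions and gives 21 after acidic work-up; the alkenyl iodide should not be reduced under these conditions.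

**Further compounds**

F1 | step 2 | N-[(2S)-2-methylbutyl]prop-2-en-1-amine | CC[C@H](C)CNCC=C
F2 | step 2 | (6E)-6-methyl-2-methylidene-N-[(2S)-2-methylbutyl]-N-(prop-2-en-1-yl)-7-(4,4,5,5-tetramethyl-1,3,2-dioxaborolan-2-yl)hept-6-enamide | C=CCN(C[C@@H](C)CC)C(=O)C(=C)CCC/C(C)=C/B1OC(C)(C)C(C)(C)O1
F3 | step 1 | trimethyl(hepta-1,6-diyn-1-yl)silane | C#CCCCC#C[Si](C)(C)C
F4 | step 1 | trimethyl[(6E)-6-methyl-7-(4,4,5,5-tetramethyl-1,3,2-dioxaborolan-2-yl)hept-6-en-1-yn-1-yl]silane | C[Si](C)(C)C#CCCC/C(C)=C/B1OC(C)(C)C(C)(C)O1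
F5 | step 12 | methyl (2S,4Z,8S,9E)-2-[(2-bromopropanoyl)oxy]-10-iodo-4,8-dimethyldeca-4,9-dienoate | I/C=C/[C@@H](C)CC/C=C(/C)C[C@@H](C(=O)OC)OC(=O)C(C)Br
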